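1. CNP0251458.2 ⇒ its deoxy precursor, a pentacyclic dienone with a benzylic CH2 (C4') and a ring-fusion C–H (C3'); the C4' ketone and the C3' hydroxyl are installed last.
2. Pentacyclic dienone ⇒ (2S)-8-aryloxy-5,7-dihydroxyflavan with an ortho (E)-3-(4-methoxyphenyl)allyl group on the aryloxy ring, by cutting C8–C3' and O7–Cα (anodic dearomative (3+2)). The strategy rests on flavan C8: it carries the aryl ether oxygen O1', sits between C7–O and C8a–O1 and para to the C5 carbonyl, and is the one carbon shared by the cyclohexadienone, pyranone and tetrahydrofuran rings.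
3. Cyclisation precursor ⇒ diaryl ether from copper-catalysed coupling of an 8-iodo-5,7-bis(methoxymethoxy)flavan with 2-allyl-3,5-dimethoxyphenol, then cross-metathesis with 4-methoxystyrene and acetal removal.
4. Iodoflavan ⇒ (2S)-isosakuranetin (C4 deoxygenation, protection, C8 iodination); allylphenol ⇒ 3,5-dimethoxyphenol (O-allylation, Claisen rearrangement).
5. Ring order: the flavan chroman comes from the chiral pool; the new pyran ring and the tetrahydrofuran ring close together in the key step; no ring is formed afterwards.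

Key step: step 9

Assumption: commercial isosakuranetin is taken as the natural (2S) enantiomer; its enantiomeric purity would be checked by chiral HPLC and raised by recrystallisation if needed.
Assumption on locants: flavan numbering (O1, C2–C8a) is kept for the isosakuranetin-derived part. The dimethoxyaryloxy ring with the new pyran ring is numbered as a chroman with primes (O1', C2' = C8, C3' = ring-fusion carbon, C4' = benzylic carbon, C5'–C8a'). Cα is the tetrahydrofuran carbon that bears the second 4-methoxyphenyl group and is bonded to C3' and to O7 (the oxygen on C7).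
Remark: the ortho (E)-3-(4-methoxyphenyl)allyl group is built by Claisen rearrangement and cross-metathesis, because direct acid-catalysed cinnamylation of 3,5-dimethoxyphenol would give ortho/para mixtures and cyclised flavan by-products.

Step 1
Reactants: 1 3,5-dimethoxyphenol; 2 allyl bromide
Product: 3 1-(allyloxy)-3,5-dimethoxybenzene
Conditions: K2CO3, acetone, reflux
Reagents that add atoms: none
Why: Williamson O-alkylation of the phenoxide with an unhindered allylic bromide (SN2).

Step 2
Reactants: 3 1-(allyloxy)-3,5-dimethoxybenzene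
Product: 4 2-allyl-3,5-dimethoxyphenol
Conditions: N,N-diethylaniline, 200 °C, sealed tube
Reagents that add atoms: none
Why: Aromatic Claisen rearrangement ([3,3]-sigmatropic shift, then tautomerisation); the two ortho positions are equivalent, so only the 2-allyl isomer should form.

Step 3
Reactants: 5 (2S)-isosakuranetin
Product: 9 (2S)-2-(4-methoxyphenyl)chroman-5,7-diol, via bis(ethyl carbonate) 6 (not isolated), via ortho-quinone methide 7 (not isolated), via flavan 7-ethyl carbonate 8 (not isolated)
Conditions: ClCO2Et, Et3N, THF, 0 °C; then NaBH4, H2O, 0 °C to rt; then aq. NaOH, rt; aq. NH4Cl work-up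
Reagents that add atoms: none
Why: Reductive deoxygenation of an ortho-acyloxy aryl ketone: borohydride reduces the C4 ketone of 6, the alkoxide takes over the neighbouring ethoxycarbonyl group and eliminates to ortho-quinone methide 7, hydride reduces 7 to the methylene compound 8, and hydroxide removes the remaining carbonate, all without touching C2.

Step 4
Reactants: 9 (2S)-2-(4-methoxyphenyl)chroman-5,7-diol
Product: 10 (2S)-5,7-bis(methoxymethoxy)-2-(4-methoxyphenyl)chroman
Conditions: MOMCl, i-Pr2NEt, CH2Cl2, 0 °C to rt
Reagents that add atoms: chloromethyl methyl ether, COCCl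
Why: Base-mediated O-alkylation of both phenols with a reactive α-chloro ether gives acetals that should survive the basic copper coupling and the metathesis.

Step 5
Reactants: 10 (2S)-5,7-bis(methoxymethoxy)-2-(4-methoxyphenyl)chroman
Product: 11 (2S)-8-iodo-5,7-bis(methoxymethoxy)-2-(4-methoxyphenyl)chroman
Conditions: N-iodosuccinimide, DMF, –20 to 0 °C, dark
Reagents that add atoms: N-iodosuccinimide, O=C1CCC(=O)N1I
Why: Electrophilic aromatic iodination of the phloroglucinol-type ring A, far more electron-rich than the anisole ring; C8 (ortho to the ring oxygen) is the more accessible free position of a 5,7-dialkoxyflavan, C6 lying between two freely rotating acetal groups (regiochemistry to be confirmed by NOE and HMBC).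

Step 6
Reactants: 11 (2S)-8-iodo-5,7-bis(methoxymethoxy)-2-(4-methoxyphenyl)chroman; 4 2-allyl-3,5-dimethoxyphenol
Product: 12 (2S)-8-(2-allyl-3,5-dimethoxyphenoxy)-5,7-bis(methoxymethoxy)-2-(4-methoxyphenyl)chroman
Conditions: CuI (20 mol%), picolinic acid (40 mol%), K3PO4, DMSO, 90 °C, argon
Reagents that add atoms: none
Why: Ullmann-type copper-catalysed C–O coupling with a picolinate ligand suited to hindered partners; the ortho acetal oxygen should assist oxidative addition, and phosphate in DMSO is too weak a base to move the allyl double bond.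

Step 7
Reactants: 12 (2S)-8-(2-allyl-3,5-dimethoxyphenoxy)-5,7-bis(methoxymethoxy)-2-(4-methoxyphenyl)chroman; 13 4-methoxystyrene
Product: 14 (2S)-8-{3,5-dimethoxy-2-[(E)-3-(4-methoxyphenyl)allyl]phenoxy}-5,7-bis(methoxymethoxy)-2-(4-methoxyphenyl)chroman
Conditions: 13 (5 equiv), second-generation Hoveyda–Grubbs catalyst RuCl2(H2IMes)(=CH-C6H4-2-O-i-Pr) (5 mol%), 1,4-benzoquinone (10 mol%), CH2Cl2, 40 °C
Reagents that add atoms: none
Why: Olefin cross-metathesis of a terminal allylarene with a styrene, driven by loss of ethene and giving the thermodynamically preferred E alkene, while benzoquinone suppresses ruthenium hydride double-bond migration.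

Step 8
Reactants: 14 (2S)-8-{3,5-dimethoxy-2-[(E)-3-(4-methoxyphenyl)allyl]phenoxy}-5,7-bis(methoxymethoxy)-2-(4-methoxyphenyl)chroman
Product: 15 (2S)-8-{3,5-dimethoxy-2-[(E)-3-(4-methoxyphenyl)allyl]phenoxy}-2-(4-methoxyphenyl)chroman-5,7-diol
Conditions: HCl (1.25 M in MeOH), THF, 0 °C to rt, argon
Reagents that add atoms: none
Why: Acid-catalysed acetal exchange to dimethoxymethane frees both phenols under conditions too mild to protonate the anethole-type alkene or to open the flavan ring.

Step 9
Reactants: 15 (2S)-8-{3,5-dimethoxy-2-[(E)-3-(4-methoxyphenyl)allyl]phenoxy}-2-(4-methoxyphenyl)chroman-5,7-diol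
Product: 18 pentacyclic dienone (2S,8S,3'S,αR) having C4'H2 plus C3'–H, via C8 aryloxy-oxocarbenium ion 16 (not isolated), via anisyl-stabilised benzylic cation 17 (not isolated)
Conditions: undivided cell, reticulated vitreous carbon anode, Pt cathode, constant current (about 2.1 F/mol), LiClO4 (0.1 M), 2,6-lutidine (2 equiv), 1,1,1,3,3,3-hexafluoropropan-2-ol/CH2Cl2 (4:1), 0 °C, 2 mM substrate
Reagents that add atoms: none
Why: Proposed new method: anodic removal of two electrons and one proton from the p-aryloxyphenol (C5–OH para to C8) gives the aryloxy-stabilised cation 16, whose C8 is attacked by the alkene carbon remote from the anisyl group in a 6-exo closure of the pyran ring (C8–C3'), and the resulting 4-methoxybenzylic cation 17 is captured by the C7 hydroxyl in a 5-exo closure of the tetrahydrofuran (O7–Cα); the closest known reaction type is the anodic or hypervalent-iodine (3+2) coupling of p-alkoxyphenols, and of quinone monoketal cations, with electron-rich styrenes to dihydrobenzofurans, here diverted by the tether to the oxygen-bearing ring carbon. The step needs site selectivity, which the three-atom O–aryl–CH2 tether secures because the alkene can reach only C8 through a six-membered ring, and chemoselectivity, which rests on the tetraoxygenated ring A being easier to oxidise than the styrene or the trialkoxyarene. C8 and C3' are set together, since the C3'–C8 and Cα–O7 bonds must lie on one face of the five-membered ring and the ring fusion is therefore cis. Cα is set in the second closure, where the anisyl group should take the position trans to C4', favoured both by the E alkene and by the reversibility of the benzylic C–O bond. The C8 face relative to the remote C2 centre is not controlled by the substrate, so 18 is expected together with its (8R,3'R,αS) diastereomer and would be separated by chromatography; lutidine keeps the medium non-acidic so that the benzylic C2–O1 bond does not ionise.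

Step 10
Reactants: 18 pentacyclic dienone (2S,8S,3'S,αR)
Product: 19 C4'-hydroxy pentacycle (2S,8S,3'S,αR; both C4' epimers)
Conditions: DDQ (1.2 equiv), CH2Cl2/H2O (18:1), 0 °C to rt
Reagents that add atoms: water, O
Why: Benzylic hydride abstraction by DDQ at C4', the only CH2 attached to a 2,4,6-trioxygenated arene (as in the C4 oxidation of 5,7-dialkoxyflavans), gives a stabilised cation that water captures, while the two anisyl-bearing C–H bonds sit on vinylogous-ester oxygens and are much less hydridic.

Step 11
Reactants: 19 C4'-hydroxy pentacycle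
Product: 20 C4'-keto pentacycle (2S,8S,3'S,αR)
Conditions: Dess–Martin periodinane, CH2Cl2, 0 °C to rt
Reagents that add atoms: none
Why: Dess–Martin oxidation of the secondary benzylic alcohol under non-basic conditions, so that both C4' epimers converge and the α-C–H ketone is not exposed to base.

Step 12
Reactants: 20 C4'-keto pentacycle
Product: 21 C3'=C4' trimethylsilyl enol ether (2S,8S,αS)
Conditions: Et3N (5 equiv), then TMSOTf (2 equiv), CH2Cl2, –20 to 0 °C; non-aqueous work-up, used directly
Reagents that add atoms: trimethylsilyl trifluoromethanesulfonate, C[Si](C)(C)OS(=O)(=O)C(F)(F)F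
Why: Soft enolisation (silyl triflate activation of the aryl ketone, then removal of the only α-hydrogen at C3' by the amine) gives the enol ether without a free enolate that could expel the β-aryloxy group.

Step 13
Reactants: 21 C3'=C4' trimethylsilyl enol ether
Product: 23 CNP0251458.2 (target; 2S,8S,3'R,αS), via silyloxy epoxide 22 (not isolated)
Conditions: dimethyldioxirane (acetone solution), CH2Cl2, –40 to 0 °C; then Bu4NF, AcOH, THF, 0 °C
Reagents that add atoms: dimethyldioxirane, CC1(C)OO1
Why: Rubottom oxidation, in which dimethyldioxirane epoxidises the electron-rich silyl enol ether and buffered fluoride collapses the silyloxy epoxide to the α-hydroxy ketone; oxygen can be delivered only to the C3' face syn to C8a (the former C3'–H face), because the other face would force a trans-fused tetrahydrofuran, so the hydroxyl should be installed with retention.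

Compound list
1 | 3,5-dimethoxyphenol | COc1cc(O)cc(OC)c1 | starting material
2 | allyl bromide | C=CCBr | starting material
3 | 1-(allyloxy)-3,5-dimethoxybenzene | C=CCOc1cc(OC)cc(OC)c1 | intermediate
4 | 2-allyl-3,5-dimethoxyphenol | C=CCc1c(O)cc(OC)cc1OC | intermediate
5 | (2S)-isosakuranetin, (2S)-5,7-dihydroxy-2-(4-methoxyphenyl)chroman-4-one | COc1ccc([C@@H]2CC(=O)c3c(O)cc(O)cc3O2)cc1 | starting material
6 | (2S)-5,7-bis(ethoxycarbonyloxy)-2-(4-methoxyphenyl)chroman-4-one | COc1ccc([C@@H]2CC(=O)c3c(OC(=O)OCC)cc(OC(=O)OCC)cc3O2)cc1 | intermediate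
7 | ortho-quinone methide, (2S)-7-(ethoxycarbonyloxy)-2-(4-methoxyphenyl)-2,3-dihydro-5H-chromen-5-one | COc1ccc([C@@H]2CC=C3C(=O)C=C(OC(=O)OCC)C=C3O2)cc1 | intermediate
8 | (2S)-5-hydroxy-2-(4-methoxyphenyl)chroman-7-yl ethyl carbonate | COc1ccc([C@@H]2CCc3c(O)cc(OC(=O)OCC)cc3O2)cc1 | intermediate
9 | (2S)-2-(4-methoxyphenyl)chroman-5,7-diol | COc1ccc([C@@H]2CCc3c(O)cc(O)cc3O2)cc1 | intermediate
10 | (2S)-5,7-bis(methoxymethoxy)-2-(4-methoxyphenyl)chroman | COc1ccc([C@@H]2CCc3c(OCOC)cc(OCOC)cc3O2)cc1 | intermediate
11 | (2S)-8-iodo-5,7-bis(methoxymethoxy)-2-(4-methoxyphenyl)chroman | COc1ccc([C@@H]2CCc3c(OCOC)cc(OCOC)c(I)c3O2)cc1 | intermediate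
12 | (2S)-8-(2-allyl-3,5-dimethoxyphenoxy)-5,7-bis(methoxymethoxy)-2-(4-methoxyphenyl)chroman | COc1ccc([C@@H]2CCc3c(OCOC)cc(OCOC)c(Oc4cc(OC)cc(OC)c4CC=C)c3O2)cc1 | intermediate
13 | 4-methoxystyrene | C=Cc1ccc(OC)cc1 | starting material
14 | (2S)-8-{3,5-dimethoxy-2-[(E)-3-(4-methoxyphenyl)allyl]phenoxy}-5,7-bis(methoxymethoxy)-2-(4-methoxyphenyl)chroman | COc1ccc([C@@H]2CCc3c(OCOC)cc(OCOC)c(Oc4cc(OC)cc(OC)c4C/C=C/c4ccc(OC)cc4)c3O2)cc1 | intermediate
15 | (2S)-8-{3,5-dimethoxy-2-[(E)-3-(4-methoxyphenyl)allyl]phenoxy}-2-(4-methoxyphenyl)chroman-5,7-diol (cyclisation precursor) | COc1ccc([C@@H]2CCc3c(O)cc(O)c(Oc4cc(OC)cc(OC)c4C/C=C/c4ccc(OC)cc4)c3O2)cc1 | intermediate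
16 | C8 aryloxy-oxocarbenium ion of 15 (C5 ketone, C7 hydroxyl, C8=O+–aryl) | COc1ccc([C@@H]2CCC3=C(O2)C(=[O+]c4cc(OC)cc(OC)c4C/C=C/c4ccc(OC)cc4)C(O)=CC3=O)cc1 | intermediate
17 | 4-methoxybenzylic cation after C8–C3' bond formation (pyran ring closed, C7 hydroxyl free) | COc1ccc([C@@H]2CCC3=C(O2)[C@@]4(Oc5cc(OC)cc(OC)c5C[C@H]4[CH+]c4ccc(OC)cc4)C(O)=CC3=O)cc1 | intermediate
18 | pentacyclic dienone (2S,8S,3'S,αR): C5 ketone with C4a=C8a and C6=C7; C8 bonded to O1' of the 5',7'-dimethoxychroman ring and to C3'; tetrahydrofuran O7–Cα(H)(4-methoxyphenyl)–C3'; C4' is CH2; C3'–H cis to C8a, anisyl on Cα trans to C4' | COc1ccc([C@@H]2CCC3=C(O2)[C@]24Oc5cc(OC)cc(OC)c5C[C@H]2[C@H](c2ccc(OC)cc2)OC4=CC3=O)cc1 | intermediate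
19 | C4'-hydroxy derivative of 18 (2S,8S,3'S,αR; mixture of C4' epimers) | COc1ccc([C@@H]2CCC3=C(O2)[C@]24Oc5cc(OC)cc(OC)c5C(O)[C@H]2[C@H](c2ccc(OC)cc2)OC4=CC3=O)cc1 | intermediate
20 | C4'-keto derivative of 18 (2S,8S,3'S,αR), a 5',7'-dimethoxychroman-4'-one with C3'–H | COc1ccc([C@@H]2CCC3=C(O2)[C@]24Oc5cc(OC)cc(OC)c5C(=O)[C@H]2[C@H](c2ccc(OC)cc2)OC4=CC3=O)cc1 | intermediate
21 | trimethylsilyl enol ether of 20 (C3'=C4', C4'–OSiMe3; 2S,8S,αS) | COc1ccc([C@@H]2CCC3=C(O2)[C@]24Oc5cc(OC)cc(OC)c5C(O[Si](C)(C)C)=C2[C@H](c2ccc(OC)cc2)OC4=CC3=O)cc1 | intermediate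
22 | C3',C4'-epoxide of 21 (epoxide oxygen on the face syn to C8a, C4' bearing OSiMe3) | COc1ccc([C@@H]2CCC3=C(O2)[C@]24Oc5cc(OC)cc(OC)c5[C@]6(O[Si](C)(C)C)O[C@@]62[C@H](c2ccc(OC)cc2)OC4=CC3=O)cc1 | intermediate
23 | CNP0251458.2 (2S,8S,3'R,αS): C4' ketone, C3' hydroxyl cis to C8a and to the anisyl group on Cα | COc1ccc([C@@H]2CCC3=C(O2)[C@]24Oc5cc(OC)cc(OC)c5C(=O)[C@@]2(O)[C@H](c2ccc(OC)cc2)OC4=CC3=O)cc1 | target

Total step count: 13.
Longest linear sequence: 11 steps (steps 3 to 13, from isosakuranetin); the phenol branch (steps 1 and 2) joins at step 6.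

Steps most likely to fail

Step 9 (anodic (3+2)). The cation is formed at the electrode in the presence of product and of the oxidisable styrene, so over-oxidation of 18, intermolecular coupling or anode passivation may outrun the 6-exo closure. The fallback separates oxidation from cyclisation and uses known reaction types. Setting out from 15, oxidation with PhI(OAc)2 in MeOH at –20 °C (oxidative dearomatisation of a p-alkoxyphenol to a quinone monoketal) should give the C8 methyl aryl mixed ketal F1, which is isolated. Ionisation of F1 with BF3·OEt2 in CH2Cl2 at –78 °C (the acid-promoted (3+2) cycloaddition of a quinone monoketal with a styrene, with loss of methanol) regenerates cation 16 in the absence of any oxidant and should come back to the route at 18.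

Step 6 (diaryl ether coupling). Oxidative addition of copper to the electron-rich, doubly ortho-oxygenated iodide may be slower than protodeiodination, or the hot basic medium may shift the allyl double bond into conjugation. The fallback exchanges the roles of the partners and uses palladium. Setting out from 11, iodine–magnesium exchange (i-PrMgCl·LiCl, THF, –20 °C), B(OMe)3 and then H2O2/NaOH should give (2S)-5,7-bis(methoxymethoxy)-2-(4-methoxyphenyl)chroman-8-ol F2. Phenol 4 is converted with Tf2O and pyridine (CH2Cl2, 0 °C) into 2-allyl-3,5-dimethoxyphenyl trifluoromethanesulfonate F3. Coupling of F2 with F3 (Pd(OAc)2, 2-di-tert-butylphosphino-2',4',6'-triisopropylbiphenyl, K3PO4, toluene, 100 °C) comes back to the route at 12.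

Step 13 (Rubottom oxidation). The oxidant has to reach the enol ether on the face syn to C8a, next to the anisyl group on Cα, so epoxidation may be slower than hydrolysis of the silyl enol ether back to 20; enolisation in step 12 may also be sluggish at the hindered ring-fusion C–H. The fallback avoids any enol derivative and brings the oxygen in by dihydroxylation. Setting out from 19, acid-catalysed dehydration (pyridinium p-toluenesulfonate, 4 Å sieves, toluene, 60 °C) should give the C3'=C4' 2H-chromene F4. OsO4 (cat.) with N-methylmorpholine N-oxide in acetone/H2O then adds both oxygens from the only face that keeps the ring fusion cis, giving the cis-3',4'-diol F5. MnO2 or Dess–Martin periodinane oxidises only the secondary benzylic alcohol of F5, and the route is rejoined at 23.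

Further compounds
F1 | step 9 | C8 methyl aryl mixed ketal of 15 (8-methoxy-8-aryloxy-7-hydroxy cyclohexadienone, C8 epimers) | COc1ccc([C@@H]2CCC3=C(O2)C(OC)(Oc4cc(OC)cc(OC)c4C/C=C/c4ccc(OC)cc4)C(O)=CC3=O)cc1
F2 | step 6 | (2S)-5,7-bis(methoxymethoxy)-2-(4-methoxyphenyl)chroman-8-ol | COc1ccc([C@@H]2CCc3c(OCOC)cc(OCOC)c(O)c3O2)cc1
F3 | step 6 | 2-allyl-3,5-dimethoxyphenyl trifluoromethanesulfonate | C=CCc1c(OS(=O)(=O)C(F)(F)F)cc(OC)cc1OC
F4 | step 13 | C3'=C4' 2H-chromene derived from 19 | COc1ccc([C@@H]2CCC3=C(O2)[C@]24Oc5cc(OC)cc(OC)c5C=C2[C@H](c2ccc(OC)cc2)OC4=CC3=O)cc1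
F5 | step 13 | cis-3',4'-diol (C3' hydroxyl syn to C8a, C4' hydroxyl cis to it) | COc1ccc([C@@H]2CCC3=C(O2)[C@]24Oc5cc(OC)cc(OC)c5[C@H](O)[C@@]2(O)[C@H](c2ccc(OC)cc2)OC4=CC3=O)cc1
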